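## Structural features

The target is a (3R)-isoflavan. Ring A (benzene) is fused to the oxygen heterocycle ring C (O1, C2, C3, C4, C4a, C8a) to form a chroman, and C3 carries ring B through the C3–C1' bond. Ring A has a methoxy group at C5 and a free hydroxyl at C7. Ring B has a free hydroxyl at C2', a prenyl chain at C3' and a methoxy group at C4', so three contiguous positions next to the ring junction are substituted. C3 is the only stereocentre; it has no stereogenic neighbour, lies between the methylene groups C2 and C4, and carries no heteroatom or carbonyl group, so nothing in the target can direct its configuration. The fragile parts are the two electron-rich free phenols (oxidation) and the prenyl alkene, which is hydrogenated over palladium and cyclises onto the neighbouring 2'-hydroxyl under acid. The real difficulty is twofold: enantiocontrol at an isolated benzylic C–H stereocentre, and telling three phenolic oxygens apart (O1 must become the ring ether, the oxygens at C7 and C2' must end free, and only the one at C2' may be allylated). The feature used here is that the 2'-oxygen is four atoms from C4 (O–C2'–C1'–C3–C4): a bond from it to C4 closes a five-membered dihydrobenzofuran, the ring of a pterocarpan, and because C4 is benzylic to the electron-rich ring A that bond can be cut again by hydrogenolysis. With this extra bond C3 and C4 become neighbours in a cis-disubstituted ring that a carbene at C3 can close by inserting into a C4–H bond, and the ortho relation of the 2'-oxygen to C3' lets the prenyl group arrive afterwards by Claisen rearrangement.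

## Logic of the disconnections

19 to 18: no skeletal bond is cut; the C7 hydroxyl is traced back to its silyl ether. The C7 oxygen must stay masked while the 2'-oxygen is alkylated and rearranged. The forward step must be a desilylation that exposes the prenyl group neither to acid nor to strong base.

18 to 17: the C3'–CH2 bond of the prenyl group is cut and the five-carbon unit is placed on the 2'-oxygen as a tertiary allyl ether (retro-Claisen). C3' is the only free ortho position of that oxygen, so the sigmatropic shift has one place to go. The gain is a ring B without the alkene, so earlier hydrogenations are harmless. The forward step must run without acid.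

17 to 16 to 13 and 14: the alkene is traced back to an alkyne, and the O–C bond to the tertiary carbon is cut. Tertiary propargyl aryl ethers are accessible by copper-catalysed substitution, which a tertiary allyl electrophile would not allow cleanly. This requires that 13 have exactly one free phenol and that the semihydrogenation stop at the alkene.

13 to 12: in the backward direction a bond is added, from the 2'-oxygen to C4. The isolated stereocentre becomes part of a cis-fused bicycle, and the 2'-phenol is masked at the same time. The forward hydrogenolysis must cut only this doubly activated benzylic C–O bond; C4 then becomes CH2 and its configuration is erased.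

12 to 11: the O1–C2 bond is cut to a primary alcohol and the ring A phenol. Since the 2'-oxygen is tied up, only one phenol can close the ring. The closure needs the cis relation at C3 and C4 and conditions that generate no benzylic cation.

11 to 10: the CH2OH is traced back to a methyl ester and the phenol to its pivalate; one hydride reagent does both. The ester must be reduced before C3, which is α to it, can epimerise.

10 to 9 (key disconnection): the C3–C4 bond is cut between a carbene carbon and the ether methylene. The whole skeleton falls into an arylacetate unit and a benzyl unit joined only through the ether oxygen. The forward step demands catalyst control of both the cis relation and the absolute configuration, and a substrate with no O–H group. A check of the descriptors shows that the cis ester 10 is (2R,3S) and that its C3 maps onto (3R) in 19, so the structures of 9 and 10 are kept unchanged.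

9 to 8 to 7: the diazo group is removed, then the C1'–CH2 bond of the acetate arm is cut to an aryl bromide. Arylation of a zinc ester enolate is nearly neutral and spares the pivalate. This replaces a multistep one-carbon homologation of a salicylaldehyde bearing a free phenol.

7 to 5 and 6: the ether bond between the 2'-oxygen and C4 is cut. The forward step is a Mitsunobu reaction of the benzylic alcohol; the corresponding 2,4,6-trioxygenated benzyl bromide would ionise readily and is deliberately not made, which also saves a step.

5 to 4 to 3 to 2 to 1: reduction, pivaloylation, methylation and silylation are removed in turn. The three hydroxyls of 1 are told apart by their hydrogen bonds to the formyl group: the para hydroxyl reacts first, then one of the two ortho hydroxyls, then the last chelated one. The reduction must not create a free benzylic alkoxide beside the aryl pivalate, because that invites a 1,5 acyl shift; a borane is therefore used and not a borohydride.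

## Other disconnections considered

Alternative 1: The cut goes through ring C at C4–C4a and O1–C2 and gives A1 (5-methoxyresorcinol) and the 2-arylacrolein A2. In the forward step a chiral primary amine activates A2, a ring carbon of A1 adds to its methylene carbon, C3 is protonated under control of the catalyst, and the neighbouring phenol closes onto the aldehyde carbon to give lactol A3.
- In its favour: two ring bonds and the stereocentre come from one operation, ring A needs no protecting group, ring B arrives with its prenyl group, and neither a diazo compound nor a precious metal is used. On step count and protecting-group economy it is better than the chosen plan.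
- Against it: A1 has two kinds of nucleophilic carbon, and attack through the carbon between the two hydroxyls would exchange hydroxyl and methoxy on ring A; nothing in A1 biases this beyond statistics. The stereocentre is made by proton transfer at a benzylic carbon α to an aldehyde, the most easily enolised position, and the catalyst that sets it can also erase it. A3 still needs its C2 taken down to CH2 and an acidic acetal cleavage next to the prenyl group.
- Comparison: both plans join a ring A unit to a ring B unit and close ring C late, so they are equal in convergence. The chosen plan sets C3 in a C–C bond-forming transition state at low temperature without base and then removes the carbonyl that could enolise it, which is mechanistically the more reliable control. The alternative is the shorter route if its regio- and stereocontrol held.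

Alternative 2: The cut is at C3–C4 and O1–C2 and gives the ring A ortho-quinone methide A4 (generated in the flask) and the ring B arylacetic acid A5. In the forward step a chiral isothiourea is acylated by activated A5, the catalyst-bound enolate adds to the methylene of A4, and the phenoxide lactonises to the dihydrocoumarin A6.
- In its favour: it forms the same C3–C4 bond as the chosen key step, but convergently and with ring B fully substituted, and the carbonyl carbon already sits at C2. On convergence and reagent hazard it is equal or better.
- Against it: A4 has an unsubstituted exocyclic methylene and belongs to the most reactive, least selective quinone methides, whereas this annulation is established for stabilised, substituted partners. The stereocentre of A6 is benzylic and α to a lactone carbonyl in a basic medium. The lactone must be reduced and re-closed to the cyclic ether, and an acetal must be removed with acid beside the prenyl group.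
- Comparison: in both plans C3 is created α to an ester-type carbonyl (10 here, A6 there), so in this structural liability they are equal. The difference is exposure: 10 is formed without base at low temperature and reduced at once, whereas A6 is formed under base. The step count after the key step is slightly lower for the alternative, but A5 needs the same allylation and rearrangement chemistry at an earlier stage, so the totals are similar.

Alternative 3: Four bonds of ring B are cut (C5'–C6', C2'–C3', C4'–C5', C1'–C2'), leading to the diazo ketone A7 and the ynol ether A8. In the forward step photochemical Wolff rearrangement of A7, [2+2] addition to A8, four-electron ring opening and six-electron ring closure give phenol A9, which is identical with 18. For ring B to have six members, A7 has to be an α,β-unsaturated diazomethyl ketone with a single C=C; a dienyl ketone would bring two carbons too many.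
- In its favour: the mechanism dictates the order hydroxyl, prenyl, methoxy on ring B, the 2'-phenol needs no protection, and no hydrogenation follows the introduction of the prenyl group. In regiocontrol of ring B and in the end game (one step from A9 to the target) it is better than the chosen plan.
- Against it: it creates no stereocentre. C3 must already be set in A7, where it is allylic and γ to the enone carbonyl and can be lost by dienolisation, by light or by heat. The hardest problem of the target is therefore left unsolved. A7 and A8 are sensitive, and the step needs photochemistry followed by heating.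
- Comparison: the chosen plan buys ring B and uses its key step to make C3, while the alternative builds ring B and must import C3. Making A7 enantiomerically enriched (chroman ring, stereocentre, enone, diazo group) should take more steps than the chosen route needs to reach 13, so the chosen plan is the shorter overall.

Key step: step 8

Remark on the chemistry (assumption): Rh2(S-PTTL)4, dirhodium tetrakis[N-phthaloyl-(S)-tert-leucinate], is taken to deliver the (2R,3S) ester 10, the sense expected by analogy with simpler ortho-benzyloxy aryldiazoacetates; should the hindered ring A reverse it, the mirror-image catalyst Rh2(R-PTTL)4 would be used in the same way.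

## Route

Step 1
Reactants: 1 2,4,6-trihydroxybenzaldehyde
Product: 2 2,6-dihydroxy-4-(triisopropylsilyloxy)benzaldehyde
Conditions: TIPSCl (1.05 equiv), imidazole, DMF, 0 °C
Reagents that add atoms: chlorotriisopropylsilane CC(C)[Si](Cl)(C(C)C)C(C)C
Why: Silyl ether formation; the 4-hydroxyl is the only one not held in a hydrogen bond to the formyl oxygen and is the most acidic (para to CHO), so one equivalent of the bulky chlorosilane should react there.

Step 2
Reactants: 2 2,6-dihydroxy-4-(triisopropylsilyloxy)benzaldehyde
Product: 3 2-hydroxy-6-methoxy-4-(triisopropylsilyloxy)benzaldehyde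
Conditions: MeI (1.05 equiv), K2CO3, acetone, rt
Reagents that add atoms: iodomethane CI
Why: Williamson methylation; the formyl oxygen can chelate only one of the two equivalent ortho hydroxyls at a time, so the first methylation is fast, while the hydroxyl left in 3 is locked in a strong hydrogen bond and should react much more slowly.

Step 3
Reactants: 3 2-hydroxy-6-methoxy-4-(triisopropylsilyloxy)benzaldehyde
Product: 4 2-formyl-3-methoxy-5-(triisopropylsilyloxy)phenyl pivalate
Conditions: PivCl, Et3N, DMAP (cat.), CH2Cl2, 0 °C → rt
Reagents that add atoms: pivaloyl chloride CC(C)(C)C(Cl)=O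
Why: DMAP-catalysed acylation of the last phenol; the hindered pivalate is chosen because it should resist DBU in step 7 and carries no O–H for the carbene in step 8, yet falls to hydride in step 9.

Step 4
Reactants: 4 2-formyl-3-methoxy-5-(triisopropylsilyloxy)phenyl pivalate
Product: 5 2-(hydroxymethyl)-3-methoxy-5-(triisopropylsilyloxy)phenyl pivalate
Conditions: BH3·SMe2, THF, 0 °C; MeOH quench
Reagents that add atoms: none
Why: Chemoselective borane reduction of an aldehyde beside an aryl ester; the product stays a neutral borate ester until the quench, so no free benzylic alkoxide arises that could take over the neighbouring pivaloyl group by a 1,5 acyl shift.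

Step 5
Reactants: 5 2-(hydroxymethyl)-3-methoxy-5-(triisopropylsilyloxy)phenyl pivalate; 6 2-bromo-5-methoxyphenol
Product: 7 2-[(2-bromo-5-methoxyphenoxy)methyl]-3-methoxy-5-(triisopropylsilyloxy)phenyl pivalate
Conditions: PPh3, DIAD, THF, 0 °C → rt
Reagents that add atoms: none
Why: Mitsunobu etherification of a primary benzylic alcohol with an acidic ortho-bromophenol; it forms the future C4–O bond under neutral conditions and avoids a labile trioxygenated benzyl bromide.

Step 6
Reactants: 7 2-[(2-bromo-5-methoxyphenoxy)methyl]-3-methoxy-5-(triisopropylsilyloxy)phenyl pivalate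
Product: 8 methyl 2-{4-methoxy-2-[2-methoxy-6-(pivaloyloxy)-4-(triisopropylsilyloxy)benzyloxy]phenyl}acetate
Conditions: BrCH2CO2Me, Zn, THF, rt (gives BrZnCH2CO2Me); then 7, Pd(dba)2 (cat.), P(t-Bu)3 (cat.), THF, rt → 50 °C
Reagents that add atoms: methyl bromoacetate COC(=O)CBr
Why: Palladium-catalysed α-arylation of a Reformatsky reagent (Negishi-type coupling); zerovalent palladium with the bulky electron-rich phosphine inserts into the electron-rich C–Br bond, and the weakly basic zinc enolate should leave the aryl pivalate and the silyl ether alone.

Step 7
Reactants: 8 methyl 2-{4-methoxy-2-[2-methoxy-6-(pivaloyloxy)-4-(triisopropylsilyloxy)benzyloxy]phenyl}acetate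
Product: 9 methyl 2-diazo-2-{4-methoxy-2-[2-methoxy-6-(pivaloyloxy)-4-(triisopropylsilyloxy)benzyloxy]phenyl}acetate
Conditions: p-ABSA, DBU, MeCN, 0 °C → rt
Reagents that add atoms: 4-acetamidobenzenesulfonyl azide CC(=O)Nc1ccc(cc1)S(=O)(=O)N=[N+]=[N-]
Why: Regitz diazo transfer to an arylacetate; DBU deprotonates the benzylic ester position and the sulfonyl azide, one of the safer ones, delivers the N2 unit, while the hindered pivalate resists the amidine base.

Step 8
Reactants: 9 methyl 2-diazo-2-{4-methoxy-2-[2-methoxy-6-(pivaloyloxy)-4-(triisopropylsilyloxy)benzyloxy]phenyl}acetate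
Product: 10 methyl (2R,3S)-6-methoxy-2-[2-methoxy-6-(pivaloyloxy)-4-(triisopropylsilyloxy)phenyl]-2,3-dihydrobenzofuran-3-carboxylate
Conditions: Rh2(S-PTTL)4 (1–2 mol %), toluene, −78 → −60 °C, slow addition of 9
Reagents that add atoms: none
Why: Rh2(S-PTTL)4, a chiral tetracarboxylate of divalent rhodium, takes up the diazo carbon of 9, N2 leaves, and an electrophilic donor–acceptor rhodium carbene stands at the future C3. Its empty orbital then engages one C–H bond of the OCH2 group in a concerted but asynchronous three-centre transition state with hydride-shift character, which forms the C3–C4 bond and releases the catalyst. The closest known reaction type is the enantioselective intramolecular C–H insertion of ortho-benzyloxy aryldiazoacetates to cis-2-aryl-2,3-dihydrobenzofuran-3-carboxylates under chiral dirhodium carboxylates. The one ring formed, the dihydrofuran made of C3, C1', C2', the ether oxygen and C4, closes by 1,5-insertion, the ether methylene holding the only C–H bonds within reach of a five-membered arrangement. C3 is fixed by the face of the carbene that the phthalimido walls of the catalyst leave open, and C4 by which of the two enantiotopic hydrogens is engaged, the kinetically preferred transition state placing ring A and the ester cis. The step needs site selectivity, cis selectivity and enantioselectivity: the first is secured by the ether oxygen and the electron-rich ring A, which stabilise positive charge at C4, and by the absence of any O–H group (pivalate and silyl ether); the other two rest on the catalyst at low temperature in a non-polar solvent. Slow addition should keep carbene dimerisation down, and base-free isolation is needed because epimerisation of 10 at C3 would invert the very centre that is kept.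

Step 9
Reactants: 10 methyl (2R,3S)-6-methoxy-2-[2-methoxy-6-(pivaloyloxy)-4-(triisopropylsilyloxy)phenyl]-2,3-dihydrobenzofuran-3-carboxylate
Product: 11 [(2R,3R)-2-[2-hydroxy-6-methoxy-4-(triisopropylsilyloxy)phenyl]-6-methoxy-2,3-dihydrobenzofuran-3-yl]methanol
Conditions: LiAlH4, THF, −20 → 0 °C; aq. potassium sodium tartrate work-up
Reagents that add atoms: none
Why: Hydride reduction; LiAlH4 should reduce the methyl ester to the primary alcohol and cleave the aryl pivalate in the same flask, and C3 loses its acidifying carbonyl here (the descriptor changes to R only because the priorities change), so it is configurationally secure from this point on.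

Step 10
Reactants: 11 [(2R,3R)-2-[2-hydroxy-6-methoxy-4-(triisopropylsilyloxy)phenyl]-6-methoxy-2,3-dihydrobenzofuran-3-yl]methanol
Product: 12 (6aR,11aR)-1,9-dimethoxy-3-(triisopropylsilyloxy)-6a,11a-dihydro-6H-benzofuro[3,2-c]chromene
Conditions: PPh3, DIAD, THF (dilute), 0 °C → rt
Reagents that add atoms: none
Why: Intramolecular Mitsunobu etherification (6-exo-tet); the only free phenol, on ring A, displaces the activated primary hydroxyl, and the cis relation set in step 8 lets the six-membered ring fuse onto the dihydrobenzofuran as the cis-pterocarpan without touching a stereocentre.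

Step 11
Reactants: 12 (6aR,11aR)-1,9-dimethoxy-3-(triisopropylsilyloxy)-6a,11a-dihydro-6H-benzofuro[3,2-c]chromene
Product: 13 5-methoxy-2-[(3R)-5-methoxy-7-(triisopropylsilyloxy)chroman-3-yl]phenol
Conditions: H2 (1 atm), Pd/C, EtOAc–EtOH, rt
Reagents that add atoms: none
Why: Hydrogenolysis of the benzylic C4–O bond (benzylic to the electron-rich ring A, aryloxide leaving group), the classical opening of a pterocarpan to a 2'-hydroxyisoflavan; C4 becomes CH2, C3 is not involved, and the aryl silyl ether and the non-benzylic O1–C2 bond should be inert.

Step 12
Reactants: 13 5-methoxy-2-[(3R)-5-methoxy-7-(triisopropylsilyloxy)chroman-3-yl]phenol; 14 2-methylbut-3-yn-2-ol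
Product: 16 (3R)-5-methoxy-3-[4-methoxy-2-(2-methylbut-3-yn-2-yloxy)phenyl]-7-(triisopropylsilyloxy)chroman, via 2-methylbut-3-yn-2-yl trifluoroacetate 15 (not isolated)
Conditions: 14, (CF3CO)2O, DBU, MeCN, −5 °C; then 13, CuCl2·2H2O (cat.), DBU, MeCN, 0 °C
Reagents that add atoms: none
Why: Copper-catalysed propargylic etherification; 14 is activated in the flask as 15, divalent copper chloride and DBU make it an electrophile at the tertiary carbon, and the single free phenol of 13 attacks there, a standard route to aryl 1,1-dimethylpropargyl ethers.

Step 13
Reactants: 16 (3R)-5-methoxy-3-[4-methoxy-2-(2-methylbut-3-yn-2-yloxy)phenyl]-7-(triisopropylsilyloxy)chroman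
Product: 17 (3R)-5-methoxy-3-[4-methoxy-2-(2-methylbut-3-en-2-yloxy)phenyl]-7-(triisopropylsilyloxy)chroman
Conditions: H2 (1 atm), Pd/CaCO3 poisoned with Pb(OAc)2 (Lindlar catalyst), quinoline, EtOAc, rt
Reagents that add atoms: none
Why: Lindlar semihydrogenation of a terminal alkyne; the poisoned catalyst with quinoline should stop at the terminal alkene and leave the aryl ethers untouched.

Step 14
Reactants: 17 (3R)-5-methoxy-3-[4-methoxy-2-(2-methylbut-3-en-2-yloxy)phenyl]-7-(triisopropylsilyloxy)chroman
Product: 18 3-methoxy-2-(3-methylbut-2-en-1-yl)-6-[(3R)-5-methoxy-7-(triisopropylsilyloxy)chroman-3-yl]phenol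
Conditions: PhNEt2, 130 °C
Reagents that add atoms: none
Why: Aromatic Claisen rearrangement ([3,3]-sigmatropic), accelerated by the gem-dimethyl group; of the two ortho positions only C3' is free, so the allyl unit should arrive there with exchange of its termini as the linear prenyl group, and the basic aniline solvent suppresses acid-promoted cyclisation of the freed phenol onto the alkene.

Step 15
Reactants: 18 3-methoxy-2-(3-methylbut-2-en-1-yl)-6-[(3R)-5-methoxy-7-(triisopropylsilyloxy)chroman-3-yl]phenol
Product: 19 (3R)-3-[2-hydroxy-4-methoxy-3-(3-methylbut-2-en-1-yl)phenyl]-5-methoxychroman-7-ol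
Conditions: TBAF, AcOH, THF, 0 °C
Reagents that add atoms: none
Why: Fluoride cleavage of the aryl silyl ether; acetic acid buffers the phenoxide, so the electron-rich phenols see no strong base and the prenyl group sees no strong acid.

## Compound list

1 | 2,4,6-trihydroxybenzaldehyde | O=Cc1c(O)cc(O)cc1O | starting material
2 | 2,6-dihydroxy-4-(triisopropylsilyloxy)benzaldehyde | O=Cc1c(O)cc(O[Si](C(C)C)(C(C)C)C(C)C)cc1O | intermediate
3 | 2-hydroxy-6-methoxy-4-(triisopropylsilyloxy)benzaldehyde | COc1cc(O[Si](C(C)C)(C(C)C)C(C)C)cc(O)c1C=O | intermediate
4 | 2-formyl-3-methoxy-5-(triisopropylsilyloxy)phenyl pivalate | COc1cc(O[Si](C(C)C)(C(C)C)C(C)C)cc(OC(=O)C(C)(C)C)c1C=O | intermediate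
5 | 2-(hydroxymethyl)-3-methoxy-5-(triisopropylsilyloxy)phenyl pivalate | COc1cc(O[Si](C(C)C)(C(C)C)C(C)C)cc(OC(=O)C(C)(C)C)c1CO | intermediate
6 | 2-bromo-5-methoxyphenol | COc1ccc(Br)c(O)c1 | starting material
7 | 2-[(2-bromo-5-methoxyphenoxy)methyl]-3-methoxy-5-(triisopropylsilyloxy)phenyl pivalate | COc1ccc(Br)c(OCc2c(OC)cc(O[Si](C(C)C)(C(C)C)C(C)C)cc2OC(=O)C(C)(C)C)c1 | intermediate
8 | methyl 2-{4-methoxy-2-[2-methoxy-6-(pivaloyloxy)-4-(triisopropylsilyloxy)benzyloxy]phenyl}acetate | COC(=O)Cc1ccc(OC)cc1OCc1c(OC)cc(O[Si](C(C)C)(C(C)C)C(C)C)cc1OC(=O)C(C)(C)C | intermediate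
9 | methyl 2-diazo-2-{4-methoxy-2-[2-methoxy-6-(pivaloyloxy)-4-(triisopropylsilyloxy)benzyloxy]phenyl}acetate | COC(=O)C(=[N+]=[N-])c1ccc(OC)cc1OCc1c(OC)cc(O[Si](C(C)C)(C(C)C)C(C)C)cc1OC(=O)C(C)(C)C | intermediate
10 | methyl (2R,3S)-6-methoxy-2-[2-methoxy-6-(pivaloyloxy)-4-(triisopropylsilyloxy)phenyl]-2,3-dihydrobenzofuran-3-carboxylate (cis) | COC(=O)[C@H]1c2ccc(OC)cc2O[C@H]1c1c(OC)cc(O[Si](C(C)C)(C(C)C)C(C)C)cc1OC(=O)C(C)(C)C | intermediate
11 | [(2R,3R)-2-[2-hydroxy-6-methoxy-4-(triisopropylsilyloxy)phenyl]-6-methoxy-2,3-dihydrobenzofuran-3-yl]methanol (cis) | OC[C@H]1c2ccc(OC)cc2O[C@H]1c1c(OC)cc(O[Si](C(C)C)(C(C)C)C(C)C)cc1O | intermediate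
12 | (6aR,11aR)-1,9-dimethoxy-3-(triisopropylsilyloxy)-6a,11a-dihydro-6H-benzofuro[3,2-c]chromene (cis-pterocarpan) | C1[C@H]2c3ccc(OC)cc3O[C@H]2c2c(OC)cc(O[Si](C(C)C)(C(C)C)C(C)C)cc2O1 | intermediate
13 | 5-methoxy-2-[(3R)-5-methoxy-7-(triisopropylsilyloxy)chroman-3-yl]phenol | COc1cc(O[Si](C(C)C)(C(C)C)C(C)C)cc2c1C[C@H](c1ccc(OC)cc1O)CO2 | intermediate
14 | 2-methylbut-3-yn-2-ol | CC(C)(O)C#C | starting material
15 | 2-methylbut-3-yn-2-yl trifluoroacetate | CC(C)(OC(=O)C(F)(F)F)C#C | intermediate (not isolated)
16 | (3R)-5-methoxy-3-[4-methoxy-2-(2-methylbut-3-yn-2-yloxy)phenyl]-7-(triisopropylsilyloxy)chroman | COc1cc(O[Si](C(C)C)(C(C)C)C(C)C)cc2c1C[C@H](c1ccc(OC)cc1OC(C)(C)C#C)CO2 | intermediate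
17 | (3R)-5-methoxy-3-[4-methoxy-2-(2-methylbut-3-en-2-yloxy)phenyl]-7-(triisopropylsilyloxy)chroman | COc1cc(O[Si](C(C)C)(C(C)C)C(C)C)cc2c1C[C@H](c1ccc(OC)cc1OC(C)(C)C=C)CO2 | intermediate
18 | 3-methoxy-2-(3-methylbut-2-en-1-yl)-6-[(3R)-5-methoxy-7-(triisopropylsilyloxy)chroman-3-yl]phenol | COc1cc(O[Si](C(C)C)(C(C)C)C(C)C)cc2c1C[C@H](c1ccc(OC)c(CC=C(C)C)c1O)CO2 | intermediate
19 | (3R)-3-[2-hydroxy-4-methoxy-3-(3-methylbut-2-en-1-yl)phenyl]-5-methoxychroman-7-ol | COc1cc(O)cc2c1C[C@H](c1ccc(OC)c(CC=C(C)C)c1O)CO2 | target

## Step count and least certain steps

Total: 15 steps. Longest linear sequence: 15 steps (1 to 19; 6 and 14 are purchased).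

Step 8 (key step). The most likely failure is weak discrimination between the carbene faces and between cis and trans, or slow insertion with carbene dimerisation or addition to ring A taking over. The reason is that the ether methylene is flanked by a ring A with two ortho substituents, bulkier than the benzyl ethers on which this insertion is established. Epimerisation of the product at C3 during isolation would add to the problem. Fallback: give up catalyst-controlled enantioselection. From 9 the insertion would be run with the achiral Rh2(OAc)4 in CH2Cl2 at low temperature, which should still favour the kinetic cis ester but as the racemate, that is 10 together with its mirror image, methyl (2S,3R)-6-methoxy-2-[2-methoxy-6-(pivaloyloxy)-4-(triisopropylsilyloxy)phenyl]-2,3-dihydrobenzofuran-3-carboxylate F1. The two would be separated by preparative chromatography on a chiral stationary phase. This sets out from 9 and comes back to the route at 10.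

Step 6. Oxidative addition into the electron-rich, ortho-alkoxy C–Br bond may be slow, so that reduction of the bromide or self-condensation of the zinc enolate wins, and prolonged warming may bring acyl transfer from the pivalate. Fallback: bring in the diazo carbon and the ester together. From 5, a Mitsunobu reaction with 2-iodo-5-methoxyphenol F2 would give 2-[(2-iodo-5-methoxyphenoxy)methyl]-3-methoxy-5-(triisopropylsilyloxy)phenyl pivalate F3. Cross-coupling of F3 with ethyl diazoacetate (Pd(PPh3)4, Ag2CO3, Et3N, toluene, rt), in which the diazo group is retained, would give ethyl 2-diazo-2-{4-methoxy-2-[2-methoxy-6-(pivaloyloxy)-4-(triisopropylsilyloxy)benzyloxy]phenyl}acetate F4 without a diazo transfer. Insertion as in step 8 would give ethyl (2R,3S)-6-methoxy-2-[2-methoxy-6-(pivaloyloxy)-4-(triisopropylsilyloxy)phenyl]-2,3-dihydrobenzofuran-3-carboxylate F5, and LiAlH4 would convert F5 into 11. This sets out from 5 and comes back at 11.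

Step 9. The most likely failure is early loss of the temporary C4–O bond: once the pivalate is cleaved, the ring A phenoxide sits ortho to C4 and can expel the ring B aryloxide, and excess hydride would then reduce C4, freeing both phenols before ring C is closed. Base-induced β-elimination through the ester enolate and partial desilylation are lesser risks. Fallback: separate the ester reduction from the release of the phenol. From 10, Me3SnOH (ClCH2CH2Cl, 70 °C) would cleave only the methyl ester to (2R,3S)-6-methoxy-2-[2-methoxy-6-(pivaloyloxy)-4-(triisopropylsilyloxy)phenyl]-2,3-dihydrobenzofuran-3-carboxylic acid F6. BH3·SMe2 would reduce the acid beside the aryl pivalate to 2-[(2R,3R)-3-(hydroxymethyl)-6-methoxy-2,3-dihydrobenzofuran-2-yl]-3-methoxy-5-(triisopropylsilyloxy)phenyl pivalate F7. MsCl and Et3N would give 2-[(2R,3R)-6-methoxy-3-(methylsulfonyloxymethyl)-2,3-dihydrobenzofuran-2-yl]-3-methoxy-5-(triisopropylsilyloxy)phenyl pivalate F8. K2CO3 in MeOH at 0 °C would then remove the pivaloyl group, and the phenoxide, never in contact with hydride, should displace the mesylate at once to give 12. This sets out from 10 and comes back at 12, passing by 11 and step 10.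

Step 14. Heating may send the tertiary allyl ether down other paths: fragmentation back to 13 with loss of isoprene, cyclisation of the freed phenol onto the new alkene, or migration toward C5' by way of the blocked C1'. Fallback: directed ortho-metalation in place of the sigmatropic shift. From 13, MOMCl and i-Pr2NEt would give (3R)-5-methoxy-3-[4-methoxy-2-(methoxymethoxy)phenyl]-7-(triisopropylsilyloxy)chroman F9. n-BuLi (THF, 0 °C) should lithiate C3', the position flanked by the two oxygen substituents, and CuBr·SMe2 followed by prenyl bromide would give (3R)-5-methoxy-3-[4-methoxy-2-(methoxymethoxy)-3-(3-methylbut-2-en-1-yl)phenyl]-7-(triisopropylsilyloxy)chroman F10. Brief treatment with dilute HCl in MeOH at 0 °C would remove the acetal to give 18; this acid step carries the cyclisation risk noted for the prenyl group and is the reason the route is only a fallback. It sets out from 13 and comes back at 18, passing by steps 12 to 14.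

Step 2. Over-alkylation to the dimethyl ether, or loss of the silyl group from the para-formyl aryl silyl ether under carbonate, may erode the material. Fallback: reverse the order of the two steps. From 2, one equivalent of PivCl (Et3N, CH2Cl2, −20 °C) should stop after one acylation, because the bulky acyl group and the stronger hydrogen bond of the remaining hydroxyl make the second slow, giving 2-formyl-3-hydroxy-5-(triisopropylsilyloxy)phenyl pivalate F11. Its single hydroxyl would then be methylated (MeI, K2CO3, acetone) to 4. This sets out from 2 and comes back at 4, passing by 3.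

## Further compounds

F1 | step 8 | methyl (2S,3R)-6-methoxy-2-[2-methoxy-6-(pivaloyloxy)-4-(triisopropylsilyloxy)phenyl]-2,3-dihydrobenzofuran-3-carboxylate | COC(=O)[C@@H]1c2ccc(OC)cc2O[C@@H]1c1c(OC)cc(O[Si](C(C)C)(C(C)C)C(C)C)cc1OC(=O)C(C)(C)C
F2 | step 6 | 2-iodo-5-methoxyphenol | COc1ccc(I)c(O)c1
F3 | step 6 | 2-[(2-iodo-5-methoxyphenoxy)methyl]-3-methoxy-5-(triisopropylsilyloxy)phenyl pivalate | COc1ccc(I)c(OCc2c(OC)cc(O[Si](C(C)C)(C(C)C)C(C)C)cc2OC(=O)C(C)(C)C)c1
F4 | step 6 | ethyl 2-diazo-2-{4-methoxy-2-[2-methoxy-6-(pivaloyloxy)-4-(triisopropylsilyloxy)benzyloxy]phenyl}acetate | CCOC(=O)C(=[N+]=[N-])c1ccc(OC)cc1OCc1c(OC)cc(O[Si](C(C)C)(C(C)C)C(C)C)cc1OC(=O)C(C)(C)C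
F5 | step 6 | ethyl (2R,3S)-6-methoxy-2-[2-methoxy-6-(pivaloyloxy)-4-(triisopropylsilyloxy)phenyl]-2,3-dihydrobenzofuran-3-carboxylate | CCOC(=O)[C@H]1c2ccc(OC)cc2O[C@H]1c1c(OC)cc(O[Si](C(C)C)(C(C)C)C(C)C)cc1OC(=O)C(C)(C)C
F6 | step 9 | (2R,3S)-6-methoxy-2-[2-methoxy-6-(pivaloyloxy)-4-(triisopropylsilyloxy)phenyl]-2,3-dihydrobenzofuran-3-carboxylic acid | OC(=O)[C@H]1c2ccc(OC)cc2O[C@H]1c1c(OC)cc(O[Si](C(C)C)(C(C)C)C(C)C)cc1OC(=O)C(C)(C)C
F7 | step 9 | 2-[(2R,3R)-3-(hydroxymethyl)-6-methoxy-2,3-dihydrobenzofuran-2-yl]-3-methoxy-5-(triisopropylsilyloxy)phenyl pivalate | OC[C@H]1c2ccc(OC)cc2O[C@H]1c1c(OC)cc(O[Si](C(C)C)(C(C)C)C(C)C)cc1OC(=O)C(C)(C)C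
F8 | step 9 | 2-[(2R,3R)-6-methoxy-3-(methylsulfonyloxymethyl)-2,3-dihydrobenzofuran-2-yl]-3-methoxy-5-(triisopropylsilyloxy)phenyl pivalate | CS(=O)(=O)OC[C@H]1c2ccc(OC)cc2O[C@H]1c1c(OC)cc(O[Si](C(C)C)(C(C)C)C(C)C)cc1OC(=O)C(C)(C)C
F9 | step 14 | (3R)-5-methoxy-3-[4-methoxy-2-(methoxymethoxy)phenyl]-7-(triisopropylsilyloxy)chroman | COc1cc(O[Si](C(C)C)(C(C)C)C(C)C)cc2c1C[C@H](c1ccc(OC)cc1OCOC)CO2
F10 | step 14 | (3R)-5-methoxy-3-[4-methoxy-2-(methoxymethoxy)-3-(3-methylbut-2-en-1-yl)phenyl]-7-(triisopropylsilyloxy)chroman | COc1cc(O[Si](C(C)C)(C(C)C)C(C)C)cc2c1C[C@H](c1ccc(OC)c(CC=C(C)C)c1OCOC)CO2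
F11 | step 2 | 2-formyl-3-hydroxy-5-(triisopropylsilyloxy)phenyl pivalate | O=Cc1c(O)cc(O[Si](C(C)C)(C(C)C)C(C)C)cc1OC(=O)C(C)(C)C
A1 | alternative 1 | 5-methoxyresorcinol (5-methoxybenzene-1,3-diol) | COc1cc(O)cc(O)c1
A2 | alternative 1 | 2-[4-methoxy-2-(methoxymethoxy)-3-(3-methylbut-2-en-1-yl)phenyl]prop-2-enal | C=C(C=O)c1ccc(OC)c(CC=C(C)C)c1OCOC
A3 | alternative 1 | (3R)-3-[4-methoxy-2-(methoxymethoxy)-3-(3-methylbut-2-en-1-yl)phenyl]-5-methoxychroman-2,7-diol (anomeric mixture) | COc1cc(O)cc2c1C[C@H](c1ccc(OC)c(CC=C(C)C)c1OCOC)C(O)O2
A4 | alternative 2 | 5-methoxy-6-methylidene-3-(triisopropylsilyloxy)cyclohexa-2,4-dien-1-one | C=C1C(=O)C=C(O[Si](C(C)C)(C(C)C)C(C)C)C=C1OC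
A5 | alternative 2 | 2-[4-methoxy-2-(methoxymethoxy)-3-(3-methylbut-2-en-1-yl)phenyl]acetic acid | OC(=O)Cc1ccc(OC)c(CC=C(C)C)c1OCOC
A6 | alternative 2 | (3R)-3-[4-methoxy-2-(methoxymethoxy)-3-(3-methylbut-2-en-1-yl)phenyl]-5-methoxy-7-(triisopropylsilyloxy)chroman-2-one | O=C1Oc2cc(O[Si](C(C)C)(C(C)C)C(C)C)cc(OC)c2C[C@@H]1c1ccc(OC)c(CC=C(C)C)c1OCOC
A7 | alternative 3 | (E)-1-diazo-4-[(3R)-5-methoxy-7-(triisopropylsilyloxy)chroman-3-yl]but-3-en-2-one | COc1cc(O[Si](C(C)C)(C(C)C)C(C)C)cc2c1C[C@H](/C=C/C(=O)C=[N+]=[N-])CO2
A8 | alternative 3 | 1-methoxy-5-methylhex-4-en-1-yne | COC#CCC=C(C)C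
A9 | alternative 3 | 3-methoxy-2-(3-methylbut-2-en-1-yl)-6-[(3R)-5-methoxy-7-(triisopropylsilyloxy)chroman-3-yl]phenol (identical with 18) | COc1cc(O[Si](C(C)C)(C(C)C)C(C)C)cc2c1C[C@H](c1ccc(OC)c(CC=C(C)C)c1O)CO2
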